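## The problem

The target is an achiral diaryl ether in which ring A is a methyl benzoate (ester on C1) with an O-prenyl group on C2, a methyl on C4 and the bridging oxygen on C6, while ring B carries the bridging oxygen on C1', a hydroxymethyl on C2', a methoxy on C4' and a second O-prenyl on C6'. The bridging oxygen has three ortho neighbours (the ester on ring A, the carbinol carbon and an oxygen on ring B), and ring B is electron-rich, so joining two finished arenes by an Ullmann or SNAr etherification is unattractive. There is no stereocentre to set; any stereocentre that arises on the way only has to be erasable. The two aryl prenyl ethers rule out strong acid, prolonged heating, electrophilic halogen, hydrogenation and long exposure to zerovalent palladium, and the benzylic alcohol is best revealed last. The two meta oxygens of ring B carry different alkyl groups and must be told apart. The enabling feature is that C4' and C6' are 1,3-related oxygens with the ether oxygen on the carbon next to C6', so ring B is a cyclohexane-1,3-dione whose C1' is the α-carbon of an acetoacetate (ketone = C6', methyl = C5'). That carbon can accept the ring A phenoxide by SN2, and C2'–C3'–C4' with its one-carbon branch is a 4,4-dialkoxybut-2-ynoate.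

## Retrosynthesis

**Carbinol.** Target 17 is traced to aldehyde 16 and then to diethyl acetal 15. No skeletal bond is cut; only the benzylic C–H bond is made in the forward direction. The C2' branch arrives from the ynoate at the aldehyde oxidation level, and an acetal tolerates every basic and palladium-mediated step before it. The forward steps need only a mild hydrolysis that spares prenyl ethers and a hydride that reduces an aldehyde beside a hindered ester.

**C6' prenyl ether.** Cutting the O6'–prenyl bond of 15 gives phenol 14 and prenyl bromide 2. This oxygen is the ketone oxygen of the acetoacetate during ring construction, so it cannot carry its prenyl group earlier. The forward reaction is a plain Williamson etherification.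

**Aromatization and the C4' methyl.** Phenol 14 is the decarboxylated, aromatized form of dienone ester 12 (C1'–CO2 bond cut in the forward sense). Compound 12 is the O4'-methyl enol ether of dione 11 (O4'–CH3 bond). The methyl group is placed before aromatization on purpose. In 11 the two dione oxygens differ sharply, since O6' sits beside the quaternary C1' and O4' is exposed, whereas after aromatization they would be two similar phenols. The forward steps need a regioselective O-methylation and a deallylation that leaves the prenyl ether of ring A alone.

**Ring B.** Dione 11 is cut at C1'–C2' and C4'–C5' into aryloxy acetoacetate 6 and ynoate 9. This removes the whole of ring B in one operation and leaves two small acyclic pieces. The alkyne supplies the resorcinol oxidation level, so no later dehydrogenation is needed. The allyl ester on C1' keeps the donor from closing irreversibly onto the ring A ester and later serves as the trigger for aromatization. The forward reaction must add the donor through carbon, place the methyl ester cis to C1', and acylate the acetyl methyl carbon and not the oxygen.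

**Ether oxygen.** Cutting the C1'–O bond of 6 gives phenol 3 and chloro keto ester 5, the latter made from allyl acetoacetate 4. The crowded diaryl ether bond is thus made as an sp3 C–O bond by SN2 at an activated carbon, which avoids any aryl–oxygen coupling.

**Starting materials.** Phenol 3 comes from symmetric diol 1 and prenyl bromide 2 by mono-alkylation. Ynoate 9 comes from 3,3-diethoxyprop-1-yne 7 by lithiation (acetylide 8) and methoxycarbonylation.

## Roads not taken

Alternative 1: Ring A would be cut at C1–C6 and C4–C5 into pyrone A2 and ethynyl ether A3. Pyrone A2 is methyl 4-acetoxy-6-methyl-2-oxo-2H-pyran-3-carboxylate, and A3 is the ethynyl ether of the complete ring B arene with its carbinol silylated. In the forward direction A3 would add across C3 and C6 of A2 in a Diels–Alder reaction, and the bridged lactone would lose CO2 to give diaryl ether A1, which carries an acetate on C2 of ring A.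
- Merits: the plan is convergent, and A2 holds the ester, the oxygen and the methyl of ring A in the right places. The polarity of an ynol ether against an ester-bearing pyrone should send the aryloxy carbon to the carbon next to the ester. Ring B comes from an aromatic precursor, so the O4'/O6' question never arises in the key step. In that respect this road is better than the chosen plan.
- Weak points: A3 is an ynol ether of a hindered, fully differentiated trioxygenated arene. The usual entry to aryl ethynyl ethers (a dihalovinyl ether followed by elimination with a strong base) adds steps on top of a multistep arene synthesis. The cycloaddition of A2 with A3 and the loss of CO2 need heat, which invites Claisen rearrangement of the aryl prenyl ether. A1 still needs deacetylation, prenylation and desilylation.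
- Comparison: the chosen plan buys ring A and builds ring B from two small commercial pieces at or below room temperature. It pays with a regioselective methylation that Alternative 1 does not need and with a key step that has no direct precedent.

Alternative 2: Ring B would be cut at C6'–C5' and C4'–C3' in a Danheiser-type benzannulation. Heating cyclobutenone A5 , which carries the ring A aryloxy group on its sp3 carbon, with silyl ynol ether A6 would give phenol A4 through electrocyclic opening to a vinylketene, [2+2] addition, 4π opening and a 6π closure that re-forms the C6'–C1' bond.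
- Merits: A4 has O6' free and O4' silylated by construction. This is a cleaner differentiation than the chosen plan can offer.
- Weak points: A5 has no short preparation, since the hindered, ester-bearing ring A phenol must be placed on the sp3 carbon of a four-membered ring. The cascade needs sustained heating in the presence of the ring A prenyl ether. A6 is a sensitive reagent. A4 needs four further steps (prenylation, selective aryl silyl ether cleavage, methylation, carbinol release).
- Comparison: the chosen plan sets against the better differentiation of A4 a shorter end game and a steric argument, namely that the quaternary C1' of 11 shields O6'.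

Alternative 3: Ring A would be cut at C2–C3. Dienyl malonate A8 would be deprotonated at a terminal methyl, and that carbon would attack one malonate ester carbonyl, closing ring A as salicylate A7 after loss of methoxide.
- Merits: the chemistry is simple and anionic, the ring A pattern comes out correctly, and a free C2 hydroxyl is left for prenylation. The end game from A7 (prenylation, desilylation) is shorter than in the chosen plan.
- Weak points: the ring B phenol A9 must be prepared separately with three different oxygen substituents in a 1,2,4 pattern, which only moves the differentiation problem elsewhere. Joining A9 to the malonate-bearing carbon to reach A8 is a hindered addition–elimination. The vinylogous enolate of A8 must cyclize and not polymerize or deconjugate.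
- Comparison: the chosen plan builds the ring B pattern from the connectivity of an acetoacetate and an ynoate and starts from a commercial ring A, so it has no counterpart to the separate synthesis of A9.

Key step: step 5

Remark: the target has no stereogenic element. The only stereocentre on the way is the α-carbon of the acetoacetate unit, which becomes C1' (compounds 5, 6 and 10 to 13); it is racemic throughout and is destroyed in step 7.

Abbreviation: ArA = 2-(methoxycarbonyl)-5-methyl-3-[(3-methylbut-2-en-1-yl)oxy]phenyl, the ring A aryl group.

## Route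

Step 1
Reactants: 1 methyl 2,6-dihydroxy-4-methylbenzoate; 2 prenyl bromide (1-bromo-3-methylbut-2-ene)
Product: 3 methyl 2-hydroxy-4-methyl-6-[(3-methylbut-2-en-1-yl)oxy]benzoate
Conditions: 2 (1.0 equiv), K2CO3 (1.1 equiv), acetone, rt
Reagents that add atoms: none
Why: Williamson etherification of a symmetric diol; after the first alkylation the remaining hydroxyl is held in a hydrogen bond to the ester carbonyl and is much less nucleophilic, so the reaction should stop at the mono-ether.

Step 2
Reactants: 4 allyl acetoacetate (prop-2-en-1-yl 3-oxobutanoate)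
Product: 5 allyl 2-chloro-3-oxobutanoate (racemic)
Conditions: SO2Cl2 (1.0 equiv), CH2Cl2, 0 °C to rt
Reagents that add atoms: sulfuryl chloride, O=S(=O)(Cl)Cl
Why: Electrophilic α-chlorination of a β-keto ester through its enol; this ionic reaction at the doubly activated carbon is much faster than any addition to the electron-poor allyl alkene, and one equivalent limits dichlorination.

Step 3
Reactants: 3 methyl 2-hydroxy-4-methyl-6-[(3-methylbut-2-en-1-yl)oxy]benzoate; 5 allyl 2-chloro-3-oxobutanoate
Product: 6 allyl 2-(ArA-oxy)-3-oxobutanoate (racemic, keto–enol mixture)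
Conditions: K2CO3 (1.2 equiv), acetone, reflux
Reagents that add atoms: none
Why: SN2 displacement of a doubly carbonyl-activated secondary chloride by a phenoxide, the standard entry to 2-aryloxyacetoacetates; attack of the product enolate on the ring A ester would give only a non-enolizable benzofuranone that reopens, so it should not drain material.

Step 4
Reactants: 7 3,3-diethoxyprop-1-yne
Product: 9 methyl 4,4-diethoxybut-2-ynoate, via lithium acetylide 8 (not isolated)
Conditions: n-BuLi, THF, −78 °C; then ClCO2Me, −78 °C to rt
Reagents that add atoms: methyl chloroformate, COC(=O)Cl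
Why: Deprotonation of a terminal alkyne and C-acylation of the lithium acetylide with a chloroformate, a routine preparation of alkynoates that an acetal tolerates.

Step 5
Reactants: 6 allyl 2-(ArA-oxy)-3-oxobutanoate; 9 methyl 4,4-diethoxybut-2-ynoate
Product: 11 racemic allyl 1-(ArA-oxy)-2-(diethoxymethyl)-4,6-dioxocyclohex-2-ene-1-carboxylate, via open-chain Michael adduct 10 (not isolated)
Conditions: 9 (1.2 equiv), KOt-Bu (0.1 equiv), THF, 0 °C to rt; then LiN(SiMe3)2 (2.2 equiv), THF, −78 to 0 °C; cold 0.5 M HCl to pH 4
Reagents that add atoms: none
Why: Proposed new method: the potassium enolate of 6 should add through carbon to the β-carbon of ynoate 9 (C1'–C2' bond), and the allenolate should be protonated by further 6 on the side away from the bulky quaternary C1', which places the methyl ester cis to C1' in adduct 10; LiN(SiMe3)2 then removes an acetyl proton and the methyl ketone enolate attacks that ester in a 6-exo-trig Claisen condensation (C4'–C5' bond), expelling methoxide and closing ring B as the enolate of 11. The closest known reaction types are the classical Michael–Claisen annulation of acetoacetic esters with crotonates to dihydroresorcinols and the tandem Michael–Dieckmann reaction of acetonedicarboxylate anions with alkynoates to resorcinols; neither has been shown on a fully substituted α-aryloxy donor. C1' becomes a quaternary stereocentre with no controlling element, so 11 is racemic, which is harmless because step 7 removes the centre. The step needs carbon attack in both bond formations: the oxygen adducts (enol ether, enol lactone) and the benzofuranone from attack of the C1' enolate on the ring A ester are not stabilized and should revert, while the dione enolate of 11 is the thermodynamic sink. It also needs the vinyl anion to be quenched before it attacks the acetyl group (acyl migration through a four-membered alkoxide), which is why the addition is run with catalytic base and the pronucleophile as proton source before the strong base is added.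

Step 6
Reactants: 11 allyl 1-(ArA-oxy)-2-(diethoxymethyl)-4,6-dioxocyclohex-2-ene-1-carboxylate
Product: 12 allyl 1-(ArA-oxy)-2-(diethoxymethyl)-4-methoxy-6-oxocyclohexa-2,4-diene-1-carboxylate (racemic; used without storage)
Conditions: Me2SO4 (1.1 equiv), K2CO3 (1.5 equiv), acetone, 0 °C to rt
Reagents that add atoms: dimethyl sulfate, COS(=O)(=O)OC
Why: O-Alkylation of the potassium enolate of a cyclic 1,3-dione by a hard electrophile; O6' is flanked by the quaternary C1' and can be held by potassium in a chelate with the C1' ester carbonyl, whereas O4' is exposed, so methylation should go to O4', the same steric bias that directs enol ether formation in 4,4-disubstituted cyclohexane-1,3-diones to the remote oxygen.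

Step 7
Reactants: 12 allyl 1-(ArA-oxy)-2-(diethoxymethyl)-4-methoxy-6-oxocyclohexa-2,4-diene-1-carboxylate
Product: 14 methyl 2-[2-(diethoxymethyl)-6-hydroxy-4-methoxyphenoxy]-4-methyl-6-[(3-methylbut-2-en-1-yl)oxy]benzoate, via dienone carboxylic acid 13 (not isolated)
Conditions: Pd(PPh3)4 (5 mol %), HCO2H (2 equiv), Et3N (2.5 equiv), THF, rt
Reagents that add atoms: none
Why: Tsuji-type deallylation of an allyl β-keto ester by zerovalent palladium with formate as hydride donor; ionization gives carboxylate 13, whose decarboxylation delivers the aromatic phenoxide directly and erases the C1' stereocentre, and an allyl ester ionizes much faster than the hindered trisubstituted prenyl aryl ether, which should survive at room temperature.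

Step 8
Reactants: 14 methyl 2-[2-(diethoxymethyl)-6-hydroxy-4-methoxyphenoxy]-4-methyl-6-[(3-methylbut-2-en-1-yl)oxy]benzoate; 2 prenyl bromide
Product: 15 methyl 2-{2-(diethoxymethyl)-4-methoxy-6-[(3-methylbut-2-en-1-yl)oxy]phenoxy}-4-methyl-6-[(3-methylbut-2-en-1-yl)oxy]benzoate
Conditions: 2 (1.3 equiv), K2CO3, DMF, rt
Reagents that add atoms: none
Why: Williamson etherification of the only free phenol; the acetal and both esters are inert to carbonate at room temperature.

Step 9
Reactants: 15 methyl 2-{2-(diethoxymethyl)-4-methoxy-6-[(3-methylbut-2-en-1-yl)oxy]phenoxy}-4-methyl-6-[(3-methylbut-2-en-1-yl)oxy]benzoate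
Product: 16 methyl 2-{2-formyl-4-methoxy-6-[(3-methylbut-2-en-1-yl)oxy]phenoxy}-4-methyl-6-[(3-methylbut-2-en-1-yl)oxy]benzoate
Conditions: PPTS (0.2 equiv), acetone–H2O, rt
Reagents that add atoms: water, O
Why: Acid-catalysed hydrolysis of an aryl diethyl acetal through a benzylic oxocarbenium ion, fast under weakly acidic buffered conditions that leave aryl prenyl ethers and the ester untouched.

Step 10
Reactants: 16 methyl 2-{2-formyl-4-methoxy-6-[(3-methylbut-2-en-1-yl)oxy]phenoxy}-4-methyl-6-[(3-methylbut-2-en-1-yl)oxy]benzoate
Product: 17 methyl 2-{2-(hydroxymethyl)-4-methoxy-6-[(3-methylbut-2-en-1-yl)oxy]phenoxy}-4-methyl-6-[(3-methylbut-2-en-1-yl)oxy]benzoate (CNP0561346.0)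
Conditions: NaBH4, MeOH–THF, 0 °C
Reagents that add atoms: none
Why: Chemoselective hydride reduction; NaBH4 reduces the aldehyde at 0 °C and leaves the doubly ortho-substituted methyl ester and the alkenes alone.

## Compound list

1 | methyl 2,6-dihydroxy-4-methylbenzoate | COC(=O)c1c(O)cc(C)cc1O | starting material
2 | prenyl bromide (1-bromo-3-methylbut-2-ene) | CC(C)=CCBr | starting material
3 | methyl 2-hydroxy-4-methyl-6-[(3-methylbut-2-en-1-yl)oxy]benzoate | COC(=O)c1c(O)cc(C)cc1OCC=C(C)C | intermediate
4 | allyl acetoacetate (prop-2-en-1-yl 3-oxobutanoate) | CC(=O)CC(=O)OCC=C | starting material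
5 | allyl 2-chloro-3-oxobutanoate (racemic) | CC(=O)C(Cl)C(=O)OCC=C | intermediate
6 | prop-2-en-1-yl 2-{2-(methoxycarbonyl)-5-methyl-3-[(3-methylbut-2-en-1-yl)oxy]phenoxy}-3-oxobutanoate (racemic) | C=CCOC(=O)C(Oc1cc(C)cc(OCC=C(C)C)c1C(=O)OC)C(C)=O | intermediate
7 | 3,3-diethoxyprop-1-yne | CCOC(OCC)C#C | starting material
8 | lithium 3,3-diethoxyprop-1-yn-1-ide | [Li]C#CC(OCC)OCC | intermediate (not isolated)
9 | methyl 4,4-diethoxybut-2-ynoate | CCOC(OCC)C#CC(=O)OC | intermediate
10 | 1-allyl 5-methyl (3E)-2-acetyl-3-(diethoxymethyl)-2-{2-(methoxycarbonyl)-5-methyl-3-[(3-methylbut-2-en-1-yl)oxy]phenoxy}pent-3-enedioate (racemic) | C=CCOC(=O)C(Oc1cc(C)cc(OCC=C(C)C)c1C(=O)OC)(C(C)=O)/C(C(OCC)OCC)=C\C(=O)OC | intermediate (not isolated)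
11 | prop-2-en-1-yl 2-(diethoxymethyl)-1-{2-(methoxycarbonyl)-5-methyl-3-[(3-methylbut-2-en-1-yl)oxy]phenoxy}-4,6-dioxocyclohex-2-ene-1-carboxylate (racemic; drawn as the diketone) | C=CCOC(=O)C1(Oc2cc(C)cc(OCC=C(C)C)c2C(=O)OC)C(C(OCC)OCC)=CC(=O)CC1=O | intermediate
12 | prop-2-en-1-yl 2-(diethoxymethyl)-4-methoxy-1-{2-(methoxycarbonyl)-5-methyl-3-[(3-methylbut-2-en-1-yl)oxy]phenoxy}-6-oxocyclohexa-2,4-diene-1-carboxylate (racemic) | C=CCOC(=O)C1(Oc2cc(C)cc(OCC=C(C)C)c2C(=O)OC)C(C(OCC)OCC)=CC(OC)=CC1=O | intermediate
13 | 2-(diethoxymethyl)-4-methoxy-1-{2-(methoxycarbonyl)-5-methyl-3-[(3-methylbut-2-en-1-yl)oxy]phenoxy}-6-oxocyclohexa-2,4-diene-1-carboxylic acid (racemic) | OC(=O)C1(Oc2cc(C)cc(OCC=C(C)C)c2C(=O)OC)C(C(OCC)OCC)=CC(OC)=CC1=O | intermediate (not isolated)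
14 | methyl 2-[2-(diethoxymethyl)-6-hydroxy-4-methoxyphenoxy]-4-methyl-6-[(3-methylbut-2-en-1-yl)oxy]benzoate | COC(=O)c1c(OCC=C(C)C)cc(C)cc1Oc1c(C(OCC)OCC)cc(OC)cc1O | intermediate
15 | methyl 2-{2-(diethoxymethyl)-4-methoxy-6-[(3-methylbut-2-en-1-yl)oxy]phenoxy}-4-methyl-6-[(3-methylbut-2-en-1-yl)oxy]benzoate | COC(=O)c1c(OCC=C(C)C)cc(C)cc1Oc1c(C(OCC)OCC)cc(OC)cc1OCC=C(C)C | intermediate
16 | methyl 2-{2-formyl-4-methoxy-6-[(3-methylbut-2-en-1-yl)oxy]phenoxy}-4-methyl-6-[(3-methylbut-2-en-1-yl)oxy]benzoate | COC(=O)c1c(OCC=C(C)C)cc(C)cc1Oc1c(C=O)cc(OC)cc1OCC=C(C)C | intermediate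
17 | methyl 2-{2-(hydroxymethyl)-4-methoxy-6-[(3-methylbut-2-en-1-yl)oxy]phenoxy}-4-methyl-6-[(3-methylbut-2-en-1-yl)oxy]benzoate | COC(=O)c1c(OCC=C(C)C)cc(C)cc1Oc1c(CO)cc(OC)cc1OCC=C(C)C | target

## Step count and risk

Total: 10 steps. Longest linear sequence: 8 steps (steps 1, 3, 5, 6, 7, 8, 9, 10). Steps 2 and 4 are one-step side branches.

**Step 5 (key step, proposed new method).** The most likely failure is diversion of the vinyl anion or allenolate formed in the conjugate addition. It may attack the acetyl carbonyl and migrate the acyl group, or the adduct may form with the ester trans to C1' and then fail to close, or close through oxygen. The methoxide set free in the Claisen step may also cleave the acetyl group of unreacted adduct. These problems come from the alkyne, so the fallback uses an alkene acceptor and known reactions; it sets out from 9 and 6 and comes back to the route at 14. Ynoate 9 is semihydrogenated (H2, Pd on CaCO3 poisoned with Pb(OAc)2, quinoline) to methyl (Z)-4,4-diethoxybut-2-enoate F1. Classical Michael–Claisen annulation of 6 with F1 (KOt-Bu, THF) should give the saturated dione allyl 1-(ArA-oxy)-2-(diethoxymethyl)-4,6-dioxocyclohexane-1-carboxylate F2 as a mixture of diastereomers; there is no alkene geometry to control here. O-Methylation as in step 6 (Me2SO4, K2CO3) should give the enol ether allyl 1-(ArA-oxy)-2-(diethoxymethyl)-4-methoxy-6-oxocyclohex-4-ene-1-carboxylate F3. Tsuji decarboxylation–dehydrogenation (Pd(OAc)2, PPh3, MeCN, reflux) then introduces the C1'=C2' double bond as the allyl group leaves as propene, and the resulting dienone tautomerizes to phenol 14. If the hindered enolate fails to add at all, this fallback does not help.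

**Step 6.** Poor discrimination between the two dione oxygens, or C-methylation at C5', would lower the yield of the required enol ether. The steric bias is an argument from analogy, not a certainty. The fallback aromatizes first and separates the oxygens by a size-selective protecting group; it sets out from 11 and comes back at 15. Dione 11 is deallylated and decarboxylated under the conditions of step 7 to the resorcinol methyl 2-[2-(diethoxymethyl)-4,6-dihydroxyphenoxy]-4-methyl-6-[(3-methylbut-2-en-1-yl)oxy]benzoate F4. The unhindered C4' hydroxyl is silylated (TIPSCl, imidazole, DMF, 0 °C) to the C4' triisopropylsilyl ether F5. Prenylation of the C6' hydroxyl (2, K2CO3) gives the C6' prenyl C4' silyl ether F6. Fluoride (Bu4NF, THF) frees the C4' phenol F7. Methylation (MeI, K2CO3) returns to 15.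

**Step 3.** The chelated, ortho-substituted phenoxide may attack the ketone of 5 (acetyl transfer, retro-Claisen), or 5 may sit as its unreactive enolate. Either would leave 3 unalkylated. The fallback replaces the SN2 reaction by a carbene O–H insertion; it sets out from 4 and 3 and comes back at 6. Regitz diazo transfer to 4 (4-acetamidobenzenesulfonyl azide, Et3N, MeCN) gives allyl 2-diazo-3-oxobutanoate F8. Insertion into the O–H bond of 3 with catalytic Rh2(OAc)4 in CH2Cl2 returns to 6.

**Step 1.** Over-alkylation to the bis-ether and C-prenylation of the electron-rich ring through the ambident phenoxide are the likely losses. The fallback is a Mitsunobu etherification of 1 with 3-methylbut-2-en-1-ol (PPh3, diisopropyl azodicarboxylate, THF, 0 °C), which is less prone to C-alkylation and discriminates strongly against the chelated second hydroxyl. It sets out from 1 and leads directly to 3, so it makes no new compound (entry F0).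

## Further compounds

F1 | step 5 | methyl (Z)-4,4-diethoxybut-2-enoate | CCOC(OCC)/C=C\C(=O)OC
F2 | step 5 | prop-2-en-1-yl 2-(diethoxymethyl)-1-{2-(methoxycarbonyl)-5-methyl-3-[(3-methylbut-2-en-1-yl)oxy]phenoxy}-4,6-dioxocyclohexane-1-carboxylate (racemic, mixture of diastereomers) | C=CCOC(=O)C1(Oc2cc(C)cc(OCC=C(C)C)c2C(=O)OC)C(C(OCC)OCC)CC(=O)CC1=O
F3 | step 5 | prop-2-en-1-yl 2-(diethoxymethyl)-4-methoxy-1-{2-(methoxycarbonyl)-5-methyl-3-[(3-methylbut-2-en-1-yl)oxy]phenoxy}-6-oxocyclohex-4-ene-1-carboxylate (racemic, mixture of diastereomers) | C=CCOC(=O)C1(Oc2cc(C)cc(OCC=C(C)C)c2C(=O)OC)C(C(OCC)OCC)CC(OC)=CC1=O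
F4 | step 6 | methyl 2-[2-(diethoxymethyl)-4,6-dihydroxyphenoxy]-4-methyl-6-[(3-methylbut-2-en-1-yl)oxy]benzoate | COC(=O)c1c(OCC=C(C)C)cc(C)cc1Oc1c(C(OCC)OCC)cc(O)cc1O
F5 | step 6 | methyl 2-{2-(diethoxymethyl)-6-hydroxy-4-[(triisopropylsilyl)oxy]phenoxy}-4-methyl-6-[(3-methylbut-2-en-1-yl)oxy]benzoate | COC(=O)c1c(OCC=C(C)C)cc(C)cc1Oc1c(C(OCC)OCC)cc(O[Si](C(C)C)(C(C)C)C(C)C)cc1O
F6 | step 6 | methyl 2-{2-(diethoxymethyl)-6-[(3-methylbut-2-en-1-yl)oxy]-4-[(triisopropylsilyl)oxy]phenoxy}-4-methyl-6-[(3-methylbut-2-en-1-yl)oxy]benzoate | COC(=O)c1c(OCC=C(C)C)cc(C)cc1Oc1c(C(OCC)OCC)cc(O[Si](C(C)C)(C(C)C)C(C)C)cc1OCC=C(C)C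
F7 | step 6 | methyl 2-{2-(diethoxymethyl)-4-hydroxy-6-[(3-methylbut-2-en-1-yl)oxy]phenoxy}-4-methyl-6-[(3-methylbut-2-en-1-yl)oxy]benzoate | COC(=O)c1c(OCC=C(C)C)cc(C)cc1Oc1c(C(OCC)OCC)cc(O)cc1OCC=C(C)C
F8 | step 3 | allyl 2-diazo-3-oxobutanoate | C=CCOC(=O)C(=[N+]=[N-])C(C)=O
F0 | step 1 | none | none
A1 | alternative 1 | methyl 2-acetoxy-6-{2-[(tert-butyldimethylsilyloxy)methyl]-4-methoxy-6-[(3-methylbut-2-en-1-yl)oxy]phenoxy}-4-methylbenzoate | COC(=O)c1c(OC(C)=O)cc(C)cc1Oc1c(CO[Si](C)(C)C(C)(C)C)cc(OC)cc1OCC=C(C)C
A2 | alternative 1 | methyl 4-acetoxy-6-methyl-2-oxo-2H-pyran-3-carboxylate | COC(=O)C1=C(OC(C)=O)C=C(C)OC1=O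
A3 | alternative 1 | tert-butyl{[2-(ethynyloxy)-5-methoxy-3-[(3-methylbut-2-en-1-yl)oxy]phenyl]methoxy}dimethylsilane | C#COc1c(CO[Si](C)(C)C(C)(C)C)cc(OC)cc1OCC=C(C)C
A4 | alternative 2 | methyl 2-{2-[(tert-butyldimethylsilyloxy)methyl]-6-hydroxy-4-[(triisopropylsilyl)oxy]phenoxy}-4-methyl-6-[(3-methylbut-2-en-1-yl)oxy]benzoate | COC(=O)c1c(OCC=C(C)C)cc(C)cc1Oc1c(CO[Si](C)(C)C(C)(C)C)cc(O[Si](C(C)C)(C(C)C)C(C)C)cc1O
A5 | alternative 2 | methyl 2-({2-[(tert-butyldimethylsilyloxy)methyl]-4-oxocyclobut-2-en-1-yl}oxy)-4-methyl-6-[(3-methylbut-2-en-1-yl)oxy]benzoate (racemic) | O=C1C=C(CO[Si](C)(C)C(C)(C)C)C1Oc1cc(C)cc(OCC=C(C)C)c1C(=O)OC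
A6 | alternative 2 | (ethynyloxy)triisopropylsilane | C#CO[Si](C(C)C)(C(C)C)C(C)C
A7 | alternative 3 | methyl 2-{2-[(tert-butyldimethylsilyloxy)methyl]-4-methoxy-6-[(3-methylbut-2-en-1-yl)oxy]phenoxy}-6-hydroxy-4-methylbenzoate | COC(=O)c1c(O)cc(C)cc1Oc1c(CO[Si](C)(C)C(C)(C)C)cc(OC)cc1OCC=C(C)C
A8 | alternative 3 | dimethyl 2-(1-{2-[(tert-butyldimethylsilyloxy)methyl]-4-methoxy-6-[(3-methylbut-2-en-1-yl)oxy]phenoxy}-3-methylbut-2-en-1-ylidene)malonate | COC(=O)C(C(=O)OC)=C(Oc1c(CO[Si](C)(C)C(C)(C)C)cc(OC)cc1OCC=C(C)C)C=C(C)C
A9 | alternative 3 | 2-[(tert-butyldimethylsilyloxy)methyl]-4-methoxy-6-[(3-methylbut-2-en-1-yl)oxy]phenol | Oc1c(CO[Si](C)(C)C(C)(C)C)cc(OC)cc1OCC=C(C)C
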